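## Retrosynthetic overview
1. The strategy rests on the fully substituted benzene ring of the tetralin. C1 bears the pyrone, C2 the CHO, C3 and C4 the OH groups, and C4a/C8a are fused to the carbocycle with C5-methyl and C8-isopropyl (pyrone atoms primed). Its six carbons are read as three alkynes (C8a≡C1, C4a≡C4, C3≡C2), and the neighbouring C3/C4 oxygens as the two ends of a SiMe2–O–SiMe2 bridge.
2. Target ⇐ acid hydrolysis (acetal, two MOM groups) ⇐ double Tamao oxidation of the two aryl–Si bonds ⇐ fully intramolecular [2+2+2] of one triyne chain, which makes C3–C4, C4a–C8a and C1–C2.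
3. Ring order: the pyrone and phenol rings are bought. The five-membered disiloxane ring, the six-membered carbocycle and the benzene ring all close in the one cyclotrimerisation, and the disiloxane ring is then excised oxidatively.
4. Triyne ⇐ Sonogashira coupling of a 3'-iodopyrone with a terminal alkyne, so C1–C3' starts as an alkyne–pyrone bond and is never a biaryl coupling. The other end of the chain already carries the disiloxane, because acetylide chemistry at silicon must precede the base-sensitive pyrone.
5. The chain C8a–C8–C7–C6–C5–C4a is the ring of (+)-menthone opened between its carbonyl carbon and the adjacent CH2 by ozonolysis of the kinetic enol silane. Each terminus then gains one carbon by a diazophosphonate homologation.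

Key step: step 15

Assumption: the target string fixes C5 as S and C8 as R but gives no sense for the hindered C1–C3' axis, so rotamers or atropisomers about this bond in the cyclotrimerisation product and all later compounds are treated as one compound.

## Route

Step 1
Reactants: 1 (+)-menthone
Product: 3 {[(3S,6R)-3-methyl-6-(propan-2-yl)cyclohex-1-en-1-yl]oxy}trimethylsilane (kinetic enol silane), via lithium enolate 2 (not isolated)
Conditions: LiN(iPr)2, THF, −78 °C; Me3SiCl, −78 °C → rt
Reagents that add atoms: chlorotrimethylsilane, C[Si](C)(C)Cl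
Why: Kinetic enolate formation and O-silylation: the hindered amide removes a proton from the ring CH2 next to the carbonyl rather than from the isopropyl-bearing methine, so the enol silane forms on the methylene side and neither stereocentre is touched.

Step 2
Reactants: 3 kinetic enol silane
Product: 5 (2R,5S)-5-methyl-6-oxo-2-(propan-2-yl)hexanoic acid, via trimethylsilyl ester 4 (not isolated)
Conditions: O3, CH2Cl2, −78 °C; Me2S, −78 °C → rt; aqueous work-up
Reagents that add atoms: ozone, [O-][O+]=O
Why: Ozonolysis of a silyl enol ether with reductive work-up: the electron-rich C=C bond is cleaved to a silyl ester and an aldehyde, the labile silyl ester hydrolyses on work-up, and the two chain ends emerge at different oxidation levels with both stereocentres carried over from menthone.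

Step 3
Reactants: 5 aldehyde acid
Product: 6 methyl (2R,5S)-5-methyl-6-oxo-2-(propan-2-yl)hexanoate
Conditions: Me3SiCHN2, toluene/MeOH, 0 °C
Reagents that add atoms: (trimethylsilyl)diazomethane, C[Si](C)(C)C=[N+]=[N-]
Why: Diazoalkane methyl esterification: proton transfer from the acid and O-methylation run under essentially neutral conditions and much faster than any reaction at the aldehyde, so the epimerisable α-methyl centre is not endangered.

Step 4
Reactants: 6 aldehyde ester
Product: 7 methyl (2R,5S)-5-methyl-2-(propan-2-yl)hept-6-ynoate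
Conditions: dimethyl (1-diazo-2-oxopropyl)phosphonate, K2CO3, MeOH, 0 °C → rt
Reagents that add atoms: dimethyl (1-diazo-2-oxopropyl)phosphonate, CC(=O)C(=[N+]=[N-])P(=O)(OC)OC
Why: Ohira–Bestmann variant of the Seyferth–Gilbert homologation: the diazophosphonate anion adds to the aldehyde faster than carbonate enolises it, loss of phosphate and N2 with a 1,2-hydrogen shift gives the terminal alkyne (future C4a≡C4), and the methyl ester is indifferent to methanol.

Step 5
Reactants: 8 3,3-diethoxyprop-1-yne; 9 1,3-dichloro-1,1,3,3-tetramethyldisiloxane (excess)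
Product: 11 1-chloro-3-(3,3-diethoxyprop-1-yn-1-yl)-1,1,3,3-tetramethyldisiloxane, via lithium acetylide 10 (not isolated)
Conditions: n-BuLi, Et2O, −78 °C; cannulated into excess 9, Et2O, −78 °C → rt; volatiles removed, bulb-to-bulb distillation
Reagents that add atoms: none
Why: Substitution at Si–Cl by a lithium acetylide: inverse addition to an excess of the bifunctional dichloride stops the reaction at monosubstitution, the volatile surplus of 9 is pumped off, and the Si–O–Si unit is bought ready-made so that no unsymmetrical siloxane condensation is needed.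

Step 6
Reactants: 7 alkyne ester; 11 chlorodisiloxane
Product: 13 methyl (2R,5S)-7-[3-(3,3-diethoxyprop-1-yn-1-yl)-1,1,3,3-tetramethyldisiloxan-1-yl]-5-methyl-2-(propan-2-yl)hept-6-ynoate, via lithium acetylide 12 (not isolated)
Conditions: LiN(SiMe3)2 (1.0 equiv), THF, −78 °C; 11, −78 → 0 °C; pH 7 work-up
Reagents that add atoms: none
Why: C-silylation of an acetylide: the sp C–H is removed faster than the hindered tertiary α-C–H of the ester, the Si–Cl bond is by far the best electrophile present, and the two silicon-bound alkynes (C4a≡C4 and C3≡C2) are thereby joined.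

Step 7
Reactants: 13 disiloxane diyne ester
Product: 15 (2R,5S)-7-[3-(3,3-diethoxyprop-1-yn-1-yl)-1,1,3,3-tetramethyldisiloxan-1-yl]-5-methyl-2-(propan-2-yl)hept-6-ynal, via aluminium hemiacetal 14 (not isolated)
Conditions: iBu2AlH (1.1 equiv), CH2Cl2, −78 °C; aq potassium sodium tartrate
Reagents that add atoms: none
Why: Partial reduction of an ester with iBu2AlH: the α-branched hemiacetal 14 persists at −78 °C and collapses to the aldehyde only on work-up, while the acetal, the alkynyl–Si bonds and the siloxane are inert to the hydride at this temperature.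

Step 8
Reactants: 15 disiloxane diyne aldehyde
Product: 16 1-(3,3-diethoxyprop-1-yn-1-yl)-1,1,3,3-tetramethyl-3-[(3S,6R)-3-methyl-6-(propan-2-yl)octa-1,7-diyn-1-yl]disiloxane
Conditions: dimethyl (diazomethyl)phosphonate, KOtBu, THF, −78 → 0 °C (anion preformed with the phosphonate in slight excess)
Reagents that add atoms: dimethyl (diazomethyl)phosphonate, COP(=O)(OC)C=[N+]=[N-]
Why: Seyferth–Gilbert homologation in its aprotic form: the preformed phosphonate anion adds to the aldehyde at −78 °C before enolisation, the only anionic by-product is non-nucleophilic dimethyl phosphate, and the methanolic carbonate of step 4, which would cleave the alkynyl–Si bonds, is avoided.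

Step 9
Reactants: 17 4-hydroxybenzaldehyde
Product: 18 4-(methoxymethoxy)benzaldehyde
Conditions: MOMCl, iPr2NEt, CH2Cl2, 0 °C → rt
Reagents that add atoms: chloromethyl methyl ether, COCCl
Why: O-alkylation of a phenol with an α-chloro ether gives an acetal-type protecting group that resists the strong bases and metal catalysts to come and is removed by the final aqueous acid.

Step 10
Reactants: 19 4-hydroxy-6-methyl-2H-pyran-2-one
Product: 20 4-(methoxymethoxy)-6-methyl-2H-pyran-2-one
Conditions: MOMCl, iPr2NEt, CH2Cl2, 0 °C
Reagents that add atoms: chloromethyl methyl ether, COCCl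
Why: O-alkylation of the vinylogous acid with a hard electrophile takes place at O4' and keeps the 2-pyrone form; blocking O4' later prevents furan formation by attack of this oxygen on the C3' alkyne.

Step 11
Reactants: 20 MOM-protected methylpyrone; 18 MOM-protected aldehyde
Product: 22 (±)-6-{2-hydroxy-2-[4-(methoxymethoxy)phenyl]ethyl}-4-(methoxymethoxy)-2H-pyran-2-one, via lithium dienolate 21 (not isolated)
Conditions: LiN(SiMe3)2, THF, −78 °C; 18; AcOH, −78 °C
Reagents that add atoms: none
Why: Vinylogous aldol addition: the silazide is strong enough only for the vinylogously acidic C6' methyl group and not for the ring C–H bonds, the dienolate reacts at its exocyclic carbon, and the carbinol centre, formed racemic, is removed in the next step.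

Step 12
Reactants: 22 aldol adduct
Product: 24 4-(methoxymethoxy)-6-{(E)-2-[4-(methoxymethoxy)phenyl]ethenyl}-2H-pyran-2-one, via benzylic mesylate 23 (not isolated)
Conditions: MsCl, Et3N (excess), CH2Cl2, 0 °C → rt
Reagents that add atoms: none
Why: Mesylation followed by E1cB elimination: the benzylic mesylate lies β to the acidified CH2 of the pyrone and is lost under amine base, and full conjugation with minimal strain favours the E alkene.

Step 13
Reactants: 24 styrylpyrone
Product: 26 3-iodo-4-(methoxymethoxy)-6-{(E)-2-[4-(methoxymethoxy)phenyl]ethenyl}-2H-pyran-2-one, via 3-lithiopyrone 25 (not isolated)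
Conditions: LiN(iPr)2, THF, −78 °C; I2, −78 °C
Reagents that add atoms: iodine, [I][I]
Why: Directed lithiation and iodinolysis: C3'–H lies between the lactone carbonyl and the chelating OMOM group and is the most acidic position once the C6' methyl has become a styryl group, so the iodine is placed regiospecifically and no electrophilic iodination is run beside the electron-rich styrene.

Step 14
Reactants: 16 terminal triyne; 26 iodopyrone
Product: 27 3-{(3R,6S)-8-[3-(3,3-diethoxyprop-1-yn-1-yl)-1,1,3,3-tetramethyldisiloxan-1-yl]-6-methyl-3-(propan-2-yl)octa-1,7-diyn-1-yl}-4-(methoxymethoxy)-6-{(E)-2-[4-(methoxymethoxy)phenyl]ethenyl}-2H-pyran-2-one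
Conditions: PdCl2(PPh3)2, CuI, Et3N, THF, rt, degassed
Reagents that add atoms: none
Why: Sonogashira coupling: zerovalent palladium inserts readily into the C3'–iodine bond of the electron-poor pyrone, a copper acetylide can form only at the one terminal alkyne, and the silyl-capped alkynes, acetal and MOM groups are inert to dry amine in the absence of fluoride or alkoxide.

Step 15
Reactants: 27 disiloxane-linked triyne
Product: 28 3-[(5S,8R)-2-(diethoxymethyl)-5-methyl-8-(propan-2-yl)-3,4-(1,1,3,3-tetramethyldisiloxane-1,3-diyl)-5,6,7,8-tetrahydronaphthalen-1-yl]-4-(methoxymethoxy)-6-{(E)-2-[4-(methoxymethoxy)phenyl]ethenyl}-2H-pyran-2-one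
Conditions: RhCl(PPh3)3 (10 mol %), toluene, high dilution, 110 °C, Ar
Reagents that add atoms: none
Why: Loss of PPh3 from RhCl(PPh3)3 frees a monovalent rhodium centre that binds the two silicon-bound alkynes and couples them oxidatively to a trivalent rhodacyclopentadiene (C3–C4), after which the pyrone-capped alkyne, delivered by the four-carbon chain, inserts and reductive elimination releases the arene (C4a–C8a and C1–C2). The closest known reaction type is the rhodium- or cobalt-catalysed [2+2+2] cycloisomerisation of fully tethered triynes, including silicon-tethered ones and aryl-capped ones that give hindered biaryls. The five-membered 1,3-disila-2-oxa ring closes in the oxidative coupling of the 1,6-diyne unit, the six-membered carbocycle closes in the intramolecular insertion of the 1,7-related alkyne, and the benzene ring closes in the reductive elimination. No stereocentre is formed and the propargylic centres C5 and C8 carry no bond that the metal attacks, so they pass unchanged; only the hindered C1–C3' axis arises, which the target leaves undefined. The step needs regiocontrol at all six ring positions and chemoselectivity for the alkynes over the styryl and pyrone C=C bonds: the first is fixed by the order C2/C3, C4/C4a, C8a/C1 of the alkynes in one chain, the second by the fact that neither alkene can reach the metallacycle. High dilution keeps intermolecular oligomerisation behind the intramolecular path.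

Step 16
Reactants: 28 arene with fused disiloxane
Product: 29 3-[(5S,8R)-2-(diethoxymethyl)-3,4-dihydroxy-5-methyl-8-(propan-2-yl)-5,6,7,8-tetrahydronaphthalen-1-yl]-4-(methoxymethoxy)-6-{(E)-2-[4-(methoxymethoxy)phenyl]ethenyl}-2H-pyran-2-one
Conditions: 30% aq H2O2, KF, KHCO3, THF/MeOH, rt, Ar; taken on without delay
Reagents that add atoms: hydrogen peroxide, OO
Why: Tamao oxidation: fluoride and hydroperoxide add to the strained, oxygen-bearing silicon atoms, the aryl group migrates from silicon to oxygen in preference to methyl, and hydrolysis frees the catechol, while the acetal shields C2 from a Dakin cleavage and bicarbonate keeps the medium mild for the pyrone.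

Step 17
Reactants: 29 catechol acetal
Product: 30 Heimiomycin A, (5S,8R)-3,4-dihydroxy-1-{4-hydroxy-6-[(E)-2-(4-hydroxyphenyl)ethenyl]-2-oxo-2H-pyran-3-yl}-5-methyl-8-(propan-2-yl)-5,6,7,8-tetrahydronaphthalene-2-carbaldehyde
Conditions: 3 M aq HCl, THF, 45 °C, Ar
Reagents that add atoms: water, O
Why: Acid-catalysed acetal hydrolysis: the diethyl acetal and both methoxymethyl ethers are O,O-acetals and fall under the same aqueous acid, to which the catechol, the aldehyde, the styrylpyrone and the two benzylic stereocentres are inert.

## Compound list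
1 | (+)-menthone, (2R,5S)-5-methyl-2-(propan-2-yl)cyclohexan-1-one | CC(C)[C@H]1CC[C@H](C)CC1=O | starting material
2 | lithium (3S,6R)-3-methyl-6-(propan-2-yl)cyclohex-1-en-1-olate | CC(C)[C@H]1CC[C@H](C)C=C1[O-].[Li+] | intermediate
3 | {[(3S,6R)-3-methyl-6-(propan-2-yl)cyclohex-1-en-1-yl]oxy}trimethylsilane | CC(C)[C@H]1CC[C@H](C)C=C1O[Si](C)(C)C | intermediate
4 | trimethylsilyl (2R,5S)-5-methyl-6-oxo-2-(propan-2-yl)hexanoate | CC(C)[C@H](C(=O)O[Si](C)(C)C)CC[C@H](C)C=O | intermediate
5 | (2R,5S)-5-methyl-6-oxo-2-(propan-2-yl)hexanoic acid | CC(C)[C@H](C(=O)O)CC[C@H](C)C=O | intermediate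
6 | methyl (2R,5S)-5-methyl-6-oxo-2-(propan-2-yl)hexanoate | CC(C)[C@H](C(=O)OC)CC[C@H](C)C=O | intermediate
7 | methyl (2R,5S)-5-methyl-2-(propan-2-yl)hept-6-ynoate | CC(C)[C@H](C(=O)OC)CC[C@H](C)C#C | intermediate
8 | 3,3-diethoxyprop-1-yne | CCOC(C#C)OCC | starting material
9 | 1,3-dichloro-1,1,3,3-tetramethyldisiloxane | C[Si](C)(Cl)O[Si](C)(C)Cl | starting material
10 | (3,3-diethoxyprop-1-yn-1-yl)lithium | CCOC(OCC)C#[C-].[Li+] | intermediate
11 | 1-chloro-3-(3,3-diethoxyprop-1-yn-1-yl)-1,1,3,3-tetramethyldisiloxane | CCOC(OCC)C#C[Si](C)(C)O[Si](C)(C)Cl | intermediate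
12 | lithium acetylide of 7 | CC(C)[C@H](C(=O)OC)CC[C@H](C)C#[C-].[Li+] | intermediate
13 | methyl (2R,5S)-7-[3-(3,3-diethoxyprop-1-yn-1-yl)-1,1,3,3-tetramethyldisiloxan-1-yl]-5-methyl-2-(propan-2-yl)hept-6-ynoate | CC(C)[C@H](C(=O)OC)CC[C@H](C)C#C[Si](C)(C)O[Si](C)(C)C#CC(OCC)OCC | intermediate
14 | diisobutylaluminium hemiacetal of 13 (both epimers at the hemiacetal carbon) | CC(C)[C@H](C(OC)O[Al](CC(C)C)CC(C)C)CC[C@H](C)C#C[Si](C)(C)O[Si](C)(C)C#CC(OCC)OCC | intermediate
15 | (2R,5S)-7-[3-(3,3-diethoxyprop-1-yn-1-yl)-1,1,3,3-tetramethyldisiloxan-1-yl]-5-methyl-2-(propan-2-yl)hept-6-ynal | CC(C)[C@H](C=O)CC[C@H](C)C#C[Si](C)(C)O[Si](C)(C)C#CC(OCC)OCC | intermediate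
16 | 1-(3,3-diethoxyprop-1-yn-1-yl)-1,1,3,3-tetramethyl-3-[(3S,6R)-3-methyl-6-(propan-2-yl)octa-1,7-diyn-1-yl]disiloxane | CC(C)[C@H](C#C)CC[C@H](C)C#C[Si](C)(C)O[Si](C)(C)C#CC(OCC)OCC | intermediate
17 | 4-hydroxybenzaldehyde | O=Cc1ccc(O)cc1 | starting material
18 | 4-(methoxymethoxy)benzaldehyde | COCOc1ccc(C=O)cc1 | intermediate
19 | 4-hydroxy-6-methyl-2H-pyran-2-one | Cc1cc(O)cc(=O)o1 | starting material
20 | 4-(methoxymethoxy)-6-methyl-2H-pyran-2-one | Cc1cc(OCOC)cc(=O)o1 | intermediate
21 | lithium dienolate of 20 (exocyclic methylene form) | C=C1C=C(OCOC)C=C([O-])O1.[Li+] | intermediate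
22 | (±)-6-{2-hydroxy-2-[4-(methoxymethoxy)phenyl]ethyl}-4-(methoxymethoxy)-2H-pyran-2-one | COCOc1ccc(cc1)C(O)Cc1cc(OCOC)cc(=O)o1 | intermediate
23 | (±)-benzylic methanesulfonate of 22 | COCOc1ccc(cc1)C(OS(C)(=O)=O)Cc1cc(OCOC)cc(=O)o1 | intermediate
24 | 4-(methoxymethoxy)-6-{(E)-2-[4-(methoxymethoxy)phenyl]ethenyl}-2H-pyran-2-one | COCOc1ccc(/C=C/c2cc(OCOC)cc(=O)o2)cc1 | intermediate
25 | 3-lithio derivative of 24 | COCOc1ccc(/C=C/c2cc(OCOC)c([Li])c(=O)o2)cc1 | intermediate
26 | 3-iodo-4-(methoxymethoxy)-6-{(E)-2-[4-(methoxymethoxy)phenyl]ethenyl}-2H-pyran-2-one | Ic1c(OCOC)cc(/C=C/c2ccc(OCOC)cc2)oc1=O | intermediate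
27 | disiloxane-linked triyne carrying the pyrone (R at the isopropyl-bearing carbon, S at the methyl-bearing carbon) | CC(C)[C@H](C#Cc1c(OCOC)cc(/C=C/c2ccc(OCOC)cc2)oc1=O)CC[C@H](C)C#C[Si](C)(C)O[Si](C)(C)C#CC(OCC)OCC | intermediate
28 | (5S,8R) hexasubstituted arene with C3–SiMe2–O–SiMe2–C4 bridge, C2 diethyl acetal and C1 pyrone | CC(C)[C@H]1CC[C@H](C)c2c3c(c(C(OCC)OCC)c(-c4c(OCOC)cc(/C=C/c5ccc(OCOC)cc5)oc4=O)c21)[Si](C)(C)O[Si]3(C)C | intermediate
29 | (5S,8R) catechol with C2 diethyl acetal and both MOM groups | CC(C)[C@H]1CC[C@H](C)c2c(O)c(O)c(C(OCC)OCC)c(-c3c(OCOC)cc(/C=C/c4ccc(OCOC)cc4)oc3=O)c21 | intermediate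
30 | Heimiomycin A | CC(C)[C@H]1CC[C@H](C)c2c(O)c(O)c(C=O)c(-c3c(O)cc(/C=C/c4ccc(O)cc4)oc3=O)c21 | target

## Count and risks
Total step count: 17.

Longest linear sequence: 11 steps from (+)-menthone (steps 1–4, 6–8, 14–17).

**1. Step 15.**
- What may go wrong: the pyrone-capped alkyne, flanked by the isopropyl-bearing carbon, may be too crowded to insert into the rhodacycle built from the two silyl alkynes. Intermolecular oligomerisation would then overtake ring closure. The pyrone or the styrene may also bind and slow the catalyst.
- Fallback: the disiloxane-tethered cyclotrimerisation is kept but run before the pyrone is attached. It sets out from 16.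
- n-BuLi (one equivalent, THF, −78 °C), then 2-isopropoxy-4,4,5,5-tetramethyl-1,3,2-dioxaborolane, then one equivalent of HCl in Et2O should give the alkynyl pinacolboronate F1.
- With no pyrone or styrene on board, cobalt conditions suited to silyl alkynes (CpCo(CO)2, xylene, reflux, irradiation) should convert it into the aryl pinacolboronate F2.
- Suzuki–Miyaura coupling with 26 (Pd2(dba)3, SPhos, K3PO4, toluene/water, 90 °C) comes back to the route at 28.
- The price is that the hindered C1–C3' bond is then made by cross-coupling.

**2. Step 16.**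
- What may go wrong: protodesilylation in place of the second aryl migration. Hydrolytic loss of the acetal once the neighbouring phenol is free, followed by Dakin cleavage of the aldehyde. Attack of hydroperoxide anion on the styrylpyrone.
- Fallback: activation of silicon is separated from the oxidation, and the nucleophilic aqueous peroxide is replaced by an electrophilic peracid in a dry medium. It sets out from 28.
- Et3N·3HF (THF, rt, molecular sieves) should open the strained Si–O–Si ring to the bis(fluorodimethylsilyl)arene F3.
- This is oxidised with mCPBA and KF in dry DMF at rt (peracid oxidation of fluorosilanes). The styryl double bond is slow toward peracid because it is conjugated with the electron-poor pyrone.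
- Hydrolysis of the aryl silyl ethers on neutral work-up comes back to the route at 29.

**3. Step 8.**
- What may go wrong: cleavage of the alkynyl–silicon bonds or scrambling of the siloxane by traces of free tert-butoxide, and epimerisation of the α-branched aldehyde before addition.
- Fallback: the diazophosphonate homologation is replaced by a Corey–Fuchs sequence. It sets out from 15.
- CBr4 and PPh3 (CH2Cl2, 0 °C, neutral) should give the 1,1-dibromoalkene F4.
- n-BuLi (two equivalents, THF, −78 °C) then triggers bromine–lithium exchange and rearrangement faster than attack at silicon. An aqueous quench at low temperature comes back to the route at 16.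

## Further compounds
F1 | step 15 | alkynyl pinacolboronate of 16 (R at the isopropyl-bearing carbon, S at the methyl-bearing carbon) | CC(C)[C@H](C#CB1OC(C)(C)C(C)(C)O1)CC[C@H](C)C#C[Si](C)(C)O[Si](C)(C)C#CC(OCC)OCC
F2 | step 15 | (5S,8R) aryl pinacolboronate with boron at C1, diethyl acetal at C2 and C3–SiMe2–O–SiMe2–C4 bridge | CC(C)[C@H]1CC[C@H](C)c2c3c(c(C(OCC)OCC)c(B4OC(C)(C)C(C)(C)O4)c21)[Si](C)(C)O[Si]3(C)C
F3 | step 16 | (5S,8R) 3,4-bis(fluorodimethylsilyl)arene derived from 28 | CC(C)[C@H]1CC[C@H](C)c2c([Si](C)(C)F)c([Si](C)(C)F)c(C(OCC)OCC)c(-c3c(OCOC)cc(/C=C/c4ccc(OCOC)cc4)oc3=O)c21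
F4 | step 8 | 1,1-dibromoalkene derived from 15 (R at the isopropyl-bearing carbon, S at the methyl-bearing carbon) | CC(C)[C@H](C=C(Br)Br)CC[C@H](C)C#C[Si](C)(C)O[Si](C)(C)C#CC(OCC)OCC
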